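**Strategy.** Everything rests on assembling the benzenoid ring of the 5,7-dihydroxycoumarin half (ring B, primed locants) from two acyclic esters instead of coupling two arenes. Its ether carbon C8' lies between the oxygenated carbons C7' and C8a', the pattern of a 2-substituted malonate, while C6', C5' and C4a' correspond to a 3-oxoglutarate. One base-mediated [3+3] double Claisen condensation therefore forms C6'–C7' and C4a'–C8a' and delivers the aromatic triol diester with the diaryl ether already in place. Its precursor is an aryloxymalonate, obtained by SN2 O-alkylation of 8-hydroxy-7-methoxycoumarin. Decarboxylation, protection of the unhindered 5'-OH, ortho-formylation and Wittig lactonization then complete the second pyranone.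

Key step: step 2

Assumption: 8-hydroxy-7-methoxycoumarin is purchased as daphnetin 7-methyl ether; the enolizable carbons of the open-chain Claisen intermediate carry no defined configuration; the target has no stereocenter.

**Step 1**
Reactants: 1 8-hydroxy-7-methoxy-2H-chromen-2-one; 2 dimethyl 2-chloropropanedioate
Product: 3 dimethyl 2-[(7-methoxy-2-oxo-2H-chromen-8-yl)oxy]propanedioate
Conditions: K2CO3, acetone, reflux
Reagents that add atoms: none
Why: Williamson-type SN2 O-alkylation of a phenoxide by an alpha-halomalonate, in which carbonate is too weak to open the lactone and the doubly activated secondary chloride is displaced readily, so the hindered ether oxygen–carbon bond is made at sp3 carbon.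

**Step 2**
Reactants: 3 dimethyl 2-[(7-methoxy-2-oxo-2H-chromen-8-yl)oxy]propanedioate; 4 dimethyl 3-oxopentanedioate (2 equiv, added slowly)
Product: 6 dimethyl 2,4,6-trihydroxy-5-[(7-methoxy-2-oxo-2H-chromen-8-yl)oxy]benzene-1,3-dicarboxylate, via open-chain Claisen adduct 5 (not isolated)
Conditions: NaOMe (4 equiv), MeOH, reflux, Ar; then 2 M HCl, 0 °C to rt
Reagents that add atoms: none
Why: The sodium enolate of 4 is acylated at C2 by one ester carbonyl of 3 (intermolecular Claisen condensation) to give the open-chain tetracarbonyl 5, and after deprotonation of its remaining CH2 the second oxoglutarate carbon attacks the other malonate ester in a 6-exo-trig Dieckmann closure that forms ring B. The resulting cyclohexanetrione still carries a hydrogen on the aryloxy carbon, so it tautomerizes to the phloroglucinol, whose phenoxide is the thermodynamic sink that pulls the reversible acylations forward. The closest known reaction type is the alkoxide condensation of malonic esters with 3-oxoglutarates to phloroglucinoldicarboxylates, supported by the use of aryloxymalonates as 1,3-bis-electrophiles toward amidines in NaOMe/MeOH. No stereocenter is formed. The step needs cross-condensation to outrun the aldol self-condensation of 4, which should be secured by the alpha-aryloxy group (it makes the ester carbonyls of 3 more electrophilic than any carbonyl of enolized 4) and by feeding 4 slowly into excess base so that little neutral 4 is present; matching methyl esters to methoxide makes transesterification degenerate. The lactone of the methoxycoumarin half should survive, since any methoxide addition to it is reversible, leaves the cis alkene untouched and is undone on acidification.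

**Step 3**
Reactants: 6 dimethyl 2,4,6-trihydroxy-5-[(7-methoxy-2-oxo-2H-chromen-8-yl)oxy]benzene-1,3-dicarboxylate
Product: 9 7-methoxy-8-(2,4,6-trihydroxyphenoxy)-2H-chromen-2-one, via ring-opened triacid salt 7 (not isolated), via lactone diacid 8 (not isolated)
Conditions: degassed 2 M NaOH, 90 °C, Ar; then 6 M HCl to pH 1, 60 °C
Reagents that add atoms: none
Why: Alkaline ester hydrolysis frees both carboxyl groups and opens the lactone of the methoxycoumarin half reversibly to the cis-cinnamate 7, and acidification recloses the lactone to 8, whose 2,4,6-trihydroxybenzoic acid units lose CO2 on gentle warming through ipso-protonation (saponification followed by protodecarboxylation of a phloroglucinolcarboxylic acid).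

**Step 4**
Reactants: 9 7-methoxy-8-(2,4,6-trihydroxyphenoxy)-2H-chromen-2-one
Product: 10 8-{2,6-dihydroxy-4-[(triisopropylsilyl)oxy]phenoxy}-7-methoxy-2H-chromen-2-one
Conditions: TIPSCl (1.0 equiv), imidazole, DMF, −20 to 0 °C
Reagents that add atoms: chlorotriisopropylsilane (TIPSCl), CC(C)[Si](Cl)(C(C)C)C(C)C
Why: Imidazole-mediated O-silylation with a bulky silyl chloride is sterically ruled, and the 5'-OH para to the ether has two ortho hydrogens whereas each of the other two hydroxyls is shielded by the twisted coumarinyloxy group, so one equivalent at low temperature should take the open site.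

**Step 5**
Reactants: 10 8-{2,6-dihydroxy-4-[(triisopropylsilyl)oxy]phenoxy}-7-methoxy-2H-chromen-2-one
Product: 12 2,4-dihydroxy-3-[(7-methoxy-2-oxo-2H-chromen-8-yl)oxy]-6-[(triisopropylsilyl)oxy]benzaldehyde, via benzylic alcohol 11 (not isolated)
Conditions: MgCl2, Et3N, (CH2O)n, THF, reflux; then 1 M HCl
Reagents that add atoms: formaldehyde (as paraformaldehyde), C=O
Why: Magnesium phenoxide-directed ortho-formylation (Casnati–Skattebøl reaction) can only strike the two equivalent C–H positions ortho to a free hydroxyl, giving one aldehyde by way of benzylic alcohol 11, which a second formaldehyde oxidizes by hydride transfer.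

**Step 6**
Reactants: 12 2,4-dihydroxy-3-[(7-methoxy-2-oxo-2H-chromen-8-yl)oxy]-6-[(triisopropylsilyl)oxy]benzaldehyde
Product: 15 7-hydroxy-8-[(7-methoxy-2-oxo-2H-chromen-8-yl)oxy]-5-[(triisopropylsilyl)oxy]-2H-chromen-2-one, via E-cinnamate 13 (not isolated), via Z-cinnamate 14 (not isolated)
Conditions: Ph3P=CHCO2Et (2 equiv), PhNEt2, reflux, Ar
Reagents that add atoms: ethyl (triphenylphosphoranylidene)acetate, CCOC(=O)C=P(c1ccccc1)(c1ccccc1)c1ccccc1
Why: Wittig olefination with a stabilized ylide gives the cinnamate, which at this temperature equilibrates to the Z isomer and lactonizes onto the only free ortho hydroxyl (the other ortho oxygen being silylated), so the pyranone closes toward the oxygen next to the ether carbon as required for C8a'.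

**Step 7**
Reactants: 15 7-hydroxy-8-[(7-methoxy-2-oxo-2H-chromen-8-yl)oxy]-5-[(triisopropylsilyl)oxy]-2H-chromen-2-one
Product: 16 5,7-dihydroxy-8-[(7-methoxy-2-oxo-2H-chromen-8-yl)oxy]-2H-chromen-2-one
Conditions: Bu4NF, AcOH, THF, 0 °C
Reagents that add atoms: none
Why: Fluoride-mediated cleavage of the aryl silyl ether driven by Si–F bond formation, buffered by acetic acid so that neither lactone meets free phenoxide or hydroxide base.

**Compound list**
1 | 8-hydroxy-7-methoxy-2H-chromen-2-one (daphnetin 7-methyl ether) | COc1ccc2ccc(=O)oc2c1O | starting material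
2 | dimethyl 2-chloropropanedioate (dimethyl chloromalonate) | COC(=O)C(Cl)C(=O)OC | starting material
3 | dimethyl 2-[(7-methoxy-2-oxo-2H-chromen-8-yl)oxy]propanedioate | COc1ccc2ccc(=O)oc2c1OC(C(=O)OC)C(=O)OC | intermediate
4 | dimethyl 3-oxopentanedioate | COC(=O)CC(=O)CC(=O)OC | starting material
5 | dimethyl 4-(methoxycarbonyl)-2-[(7-methoxy-2-oxo-2H-chromen-8-yl)oxy]-3,5-dioxoheptanedioate (open-chain Claisen adduct, enolized, no defined configuration) | COC(=O)CC(=O)C(C(=O)OC)C(=O)C(Oc1c(OC)ccc2ccc(=O)oc12)C(=O)OC | intermediate (not isolated)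
6 | dimethyl 2,4,6-trihydroxy-5-[(7-methoxy-2-oxo-2H-chromen-8-yl)oxy]benzene-1,3-dicarboxylate | COC(=O)c1c(O)c(C(=O)OC)c(O)c(Oc2c(OC)ccc3ccc(=O)oc23)c1O | intermediate
7 | 5-{3-[(Z)-2-carboxyethenyl]-2-hydroxy-6-methoxyphenoxy}-2,4,6-trihydroxybenzene-1,3-dicarboxylic acid (present in the flask as its sodium salt) | COc1ccc(/C=C\C(=O)O)c(O)c1Oc1c(O)c(C(=O)O)c(O)c(C(=O)O)c1O | intermediate (not isolated)
8 | 2,4,6-trihydroxy-5-[(7-methoxy-2-oxo-2H-chromen-8-yl)oxy]benzene-1,3-dicarboxylic acid | OC(=O)c1c(O)c(C(=O)O)c(O)c(Oc2c(OC)ccc3ccc(=O)oc23)c1O | intermediate (not isolated)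
9 | 7-methoxy-8-(2,4,6-trihydroxyphenoxy)-2H-chromen-2-one | COc1ccc2ccc(=O)oc2c1Oc1c(O)cc(O)cc1O | intermediate
10 | 8-{2,6-dihydroxy-4-[(triisopropylsilyl)oxy]phenoxy}-7-methoxy-2H-chromen-2-one | COc1ccc2ccc(=O)oc2c1Oc1c(O)cc(O[Si](C(C)C)(C(C)C)C(C)C)cc1O | intermediate
11 | 8-{2,6-dihydroxy-3-(hydroxymethyl)-4-[(triisopropylsilyl)oxy]phenoxy}-7-methoxy-2H-chromen-2-one | COc1ccc2ccc(=O)oc2c1Oc1c(O)cc(O[Si](C(C)C)(C(C)C)C(C)C)c(CO)c1O | intermediate (not isolated)
12 | 2,4-dihydroxy-3-[(7-methoxy-2-oxo-2H-chromen-8-yl)oxy]-6-[(triisopropylsilyl)oxy]benzaldehyde | COc1ccc2ccc(=O)oc2c1Oc1c(O)cc(O[Si](C(C)C)(C(C)C)C(C)C)c(C=O)c1O | intermediate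
13 | ethyl (2E)-3-{2,4-dihydroxy-3-[(7-methoxy-2-oxo-2H-chromen-8-yl)oxy]-6-[(triisopropylsilyl)oxy]phenyl}prop-2-enoate | CCOC(=O)/C=C/c1c(O)c(Oc2c(OC)ccc3ccc(=O)oc23)c(O)cc1O[Si](C(C)C)(C(C)C)C(C)C | intermediate (not isolated)
14 | ethyl (2Z)-3-{2,4-dihydroxy-3-[(7-methoxy-2-oxo-2H-chromen-8-yl)oxy]-6-[(triisopropylsilyl)oxy]phenyl}prop-2-enoate | CCOC(=O)/C=C\c1c(O)c(Oc2c(OC)ccc3ccc(=O)oc23)c(O)cc1O[Si](C(C)C)(C(C)C)C(C)C | intermediate (not isolated)
15 | 7-hydroxy-8-[(7-methoxy-2-oxo-2H-chromen-8-yl)oxy]-5-[(triisopropylsilyl)oxy]-2H-chromen-2-one | COc1ccc2ccc(=O)oc2c1Oc1c(O)cc(O[Si](C(C)C)(C(C)C)C(C)C)c2ccc(=O)oc12 | intermediate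
16 | 5,7-dihydroxy-8-[(7-methoxy-2-oxo-2H-chromen-8-yl)oxy]-2H-chromen-2-one (no stereocenter) | COc1ccc2ccc(=O)oc2c1Oc1c(O)cc(O)c2ccc(=O)oc12 | target

**Total step count:** 7. **Longest linear sequence:** 7 steps (from 1).

**Steps most likely to fail**

1. Step 2 (key step). Deprotonation of the acidic C–H of 3 may switch off its ester carbonyls, 4 may condense with itself, the sequence may stall at 5, and methoxide may isomerize the opened cinnamate of the methoxycoumarin half so that it no longer relactonizes. Fallback, from 3 back to 6, with the two C–C bonds made one at a time by known reactions: half-saponification of 3 (KOH, 1 equiv, MeOH, 0 °C; cold dilute HCl) should give the malonic half-ester 3-methoxy-2-[(7-methoxy-2-oxo-2H-chromen-8-yl)oxy]-3-oxopropanoic acid F1. Oxalyl chloride with catalytic DMF in CH2Cl2 should convert it into methyl 3-chloro-2-[(7-methoxy-2-oxo-2H-chromen-8-yl)oxy]-3-oxopropanoate F2. C-acylation of 4 as its magnesium enolate (MgCl2, Et3N, MeCN, 0 °C) with this acid chloride should give the open-chain adduct 5, now isolated. Brief NaOMe in MeOH at room temperature should then effect the intramolecular Dieckmann closure and aromatization to 6.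

2. Step 4. Silylation may be poorly site-selective or run on to bis-silyl ethers, which would later allow lactonization on the wrong oxygen. Fallback, from 9 to 16, with the discrimination moved to the aldehyde stage: Vilsmeier–Haack formylation of 9 (POCl3, DMF, MeCN, 0 °C) should give the iminium salt N-{2,4,6-trihydroxy-3-[(7-methoxy-2-oxo-2H-chromen-8-yl)oxy]benzylidene}-N-methylmethanaminium chloride F3, hydrolysed with aqueous NaOAc to 2,4,6-trihydroxy-3-[(7-methoxy-2-oxo-2H-chromen-8-yl)oxy]benzaldehyde F4. MOMCl (2.1 equiv) and iPr2NEt in CH2Cl2 at 0 °C should cap the para hydroxyl and the less hindered ortho hydroxyl. The hydroxyl wedged between the formyl group and the ether stays chelated and free, giving 2-hydroxy-4,6-bis(methoxymethoxy)-3-[(7-methoxy-2-oxo-2H-chromen-8-yl)oxy]benzaldehyde F5. Wittig olefination with Ph3P=CHCO2Et in refluxing PhNEt2 should pass through ethyl (2E)-3-{2-hydroxy-4,6-bis(methoxymethoxy)-3-[(7-methoxy-2-oxo-2H-chromen-8-yl)oxy]phenyl}prop-2-enoate F6 and its isomer ethyl (2Z)-3-{2-hydroxy-4,6-bis(methoxymethoxy)-3-[(7-methoxy-2-oxo-2H-chromen-8-yl)oxy]phenyl}prop-2-enoate F7 to the lactone 5,7-bis(methoxymethoxy)-8-[(7-methoxy-2-oxo-2H-chromen-8-yl)oxy]-2H-chromen-2-one F8. HCl in MeOH at 40 °C should remove both acetals and give 16.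

3. Step 3. The hydrogen-bonded, phenoxide-deactivated esters may hydrolyse only under forcing alkali, where the opened cis-cinnamate can isomerize to the trans acid that does not relactonize and the phloroglucinol polyanion can be oxidized by air. Fallback, from 6 to 9, without hydroxide: LiI in refluxing pyridine should cleave the two methyl esters by SN2 attack at the methyl groups while the lactone stays closed. Acidification with dilute HCl and warming to 60 °C should then give diacid 8, which decarboxylates to 9. No compound outside the list is made (F0).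

**Further compounds**
F1 | step 2 | 3-methoxy-2-[(7-methoxy-2-oxo-2H-chromen-8-yl)oxy]-3-oxopropanoic acid (racemic) | COc1ccc2ccc(=O)oc2c1OC(C(=O)O)C(=O)OC
F2 | step 2 | methyl 3-chloro-2-[(7-methoxy-2-oxo-2H-chromen-8-yl)oxy]-3-oxopropanoate (racemic) | COc1ccc2ccc(=O)oc2c1OC(C(Cl)=O)C(=O)OC
F3 | step 4 | N-{2,4,6-trihydroxy-3-[(7-methoxy-2-oxo-2H-chromen-8-yl)oxy]benzylidene}-N-methylmethanaminium chloride | C[N+](C)=Cc1c(O)cc(O)c(Oc2c(OC)ccc3ccc(=O)oc23)c1O.[Cl-]
F4 | step 4 | 2,4,6-trihydroxy-3-[(7-methoxy-2-oxo-2H-chromen-8-yl)oxy]benzaldehyde | O=Cc1c(O)cc(O)c(Oc2c(OC)ccc3ccc(=O)oc23)c1O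
F5 | step 4 | 2-hydroxy-4,6-bis(methoxymethoxy)-3-[(7-methoxy-2-oxo-2H-chromen-8-yl)oxy]benzaldehyde | COCOc1cc(OCOC)c(C=O)c(O)c1Oc1c(OC)ccc2ccc(=O)oc12
F6 | step 4 | ethyl (2E)-3-{2-hydroxy-4,6-bis(methoxymethoxy)-3-[(7-methoxy-2-oxo-2H-chromen-8-yl)oxy]phenyl}prop-2-enoate | CCOC(=O)/C=C/c1c(O)c(Oc2c(OC)ccc3ccc(=O)oc23)c(OCOC)cc1OCOC
F7 | step 4 | ethyl (2Z)-3-{2-hydroxy-4,6-bis(methoxymethoxy)-3-[(7-methoxy-2-oxo-2H-chromen-8-yl)oxy]phenyl}prop-2-enoate | CCOC(=O)/C=C\c1c(O)c(Oc2c(OC)ccc3ccc(=O)oc23)c(OCOC)cc1OCOC
F8 | step 4 | 5,7-bis(methoxymethoxy)-8-[(7-methoxy-2-oxo-2H-chromen-8-yl)oxy]-2H-chromen-2-one | COCOc1cc(OCOC)c2ccc(=O)oc2c1Oc1c(OC)ccc2ccc(=O)oc12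
F0 | step 3 | none | none
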